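**Retrosynthetic overview**

1. Apteniol E (10) comes from hydrogenation of bis-cinnamic acid 9, which comes from a double Knoevenagel–Doebner condensation of dialdehyde 6 with malonic acid (C1 and C1' carry the chains, C4 and C4' the ether oxygen).
2. The plan rests on one feature: the oxygen bridging C4 and C4' is flanked by four methoxy groups at C3, C5, C3' and C5', a tetra-ortho-substituted diaryl ether that is very hard to close by C–O coupling.
3. The C4–O–C4' bond is therefore not disconnected but bought in 4,4'-oxydibenzaldehyde (1); the four C(aryl)–OMe bonds are disconnected instead to four C(aryl)–Br bonds of bis-acetal 3 (fourfold copper-mediated methoxylation).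
4. Tetrabromide 3 comes from acetalisation of 2, which comes from fourfold bromination of 1, where the ether oxygen (ortho director) and the formyl group (meta director) point to the same four carbons.
5. No ring is formed at any stage; both benzene rings come from 1.

Key step: step 3

Assumption: the target is achiral and C2-symmetric, so no stereocentre has to be set; the E geometry of alkene 9 is transient and is erased by the final hydrogenation.

**Route**

Step 1
Reactants: 1 4,4'-oxydibenzaldehyde
Product: 2 4,4'-oxybis(3,5-dibromobenzaldehyde)
Conditions: NBS (4.6 equiv), conc. H2SO4, rt → 60 °C; ice quench, aq. NaHSO3 wash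
Reagents that add atoms: N-bromosuccinimide, O=C1CCC(=O)N1Br
Why: Electrophilic aromatic bromination with NBS in concentrated H2SO4, a reagent system known to brominate deactivated arenes including benzaldehydes, should place all four bromines at C3, C5, C3' and C5' because the aryloxy oxygen (ortho-directing, para position blocked) and the formyl group (meta-directing) address exactly these carbons.

Step 2
Reactants: 2 4,4'-oxybis(3,5-dibromobenzaldehyde)
Product: 3 4,4'-oxybis(3,5-dibromobenzaldehyde) bis(dimethyl acetal)
Conditions: HC(OMe)3 (6 equiv), p-TsOH·H2O (5 mol%), MeOH/THF, 50 °C; Et3N quench before concentration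
Reagents that add atoms: trimethyl orthoformate, COC(OC)OC; methanol, CO
Why: Acid-catalysed acetalisation, driven to completion by the orthoformate as water scavenger, should proceed readily on these electron-poor aldehydes while the aryl bromides and the diaryl ether are inert.

Step 3
Reactants: 3 4,4'-oxybis(3,5-dibromobenzaldehyde) bis(dimethyl acetal); 4 sodium methoxide
Product: 5 4,4'-oxybis(3,5-dimethoxybenzaldehyde) bis(dimethyl acetal)
Conditions: NaOMe (12 equiv, 25 wt% in MeOH), CuBr (40 mol%), DMF, 110 °C, N2; aq. NH3/NH4Cl work-up (pH about 9)
Reagents that add atoms: sodium methoxide (4), C[O-].[Na+]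
Why: NaOMe and CuBr should form a monovalent copper methoxide (the cuprate Na[Cu(OMe)2]), which adds oxidatively into a C(aryl)–Br bond to give a transient trivalent arylcopper methoxide and then eliminates reductively to release the aryl methyl ether and regenerate monovalent copper, the cycle running four times at the equivalent carbons C3, C5, C3' and C5'. The closest known reaction type is the Ullmann-type copper-catalysed methoxylation of aryl bromides, the transformation that converts 3,5-dibromo-4-hydroxybenzaldehyde into syringaldehyde, where a bromine ortho to an oxygen substituent is likewise replaced. No ring is closed and no stereocentre is created, so only chemoselectivity matters. The step needs substitution at C–Br to win over nucleophilic cleavage of the C4–O–C4' bridge by methoxide, and the acetal masking secures this because no para acceptor remains to stabilise a Meisenheimer intermediate at C4 (it also rules out Cannizzaro and Tishchenko chemistry of free aldehydes). Methoxide is the smallest oxygen nucleophile, each bromine has only one ortho neighbour, and neither ring carries an ortho C–H, so crowding is moderate and cyclisation to a dibenzofuran by intramolecular arylation is impossible. Reductive loss of bromine is held back by a high methoxide concentration, rigorous exclusion of air and the lowest temperature that still drives the fourth substitution.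

Step 4
Reactants: 5 4,4'-oxybis(3,5-dimethoxybenzaldehyde) bis(dimethyl acetal)
Product: 6 4,4'-oxybis(3,5-dimethoxybenzaldehyde)
Conditions: 1 M aq. HCl, THF, rt
Reagents that add atoms: water, O
Why: Acid-catalysed acetal hydrolysis should be fast at room temperature, and the methyl aryl ethers and the diaryl ether are stable to dilute acid.

Step 5
Reactants: 6 4,4'-oxybis(3,5-dimethoxybenzaldehyde); 7 malonic acid
Product: 9 (2E,2'E)-3,3'-[oxybis(3,5-dimethoxy-4,1-phenylene)]diacrylic acid, via bis(arylidenemalonic acid) 8 (not isolated)
Conditions: malonic acid (5 equiv), piperidine (cat.), pyridine, 90 °C → reflux; then cold aq. HCl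
Reagents that add atoms: malonic acid (7), O=C(O)CC(=O)O
Why: The Knoevenagel condensation in its Doebner modification should give the arylidenemalonic acids, which decarboxylate in hot pyridine to the thermodynamically preferred E-cinnamic acids, as is routine for the closely related 3,4,5-trimethoxybenzaldehyde.

Step 6
Reactants: 9 (2E,2'E)-3,3'-[oxybis(3,5-dimethoxy-4,1-phenylene)]diacrylic acid
Product: 10 apteniol E, 3,3'-[oxybis(3,5-dimethoxy-4,1-phenylene)]dipropanoic acid
Conditions: H2 (1 atm), 10% Pd/C, MeOH/THF, rt
Reagents that add atoms: none
Why: Heterogeneous catalytic hydrogenation over Pd/C should saturate both conjugated C=C bonds at atmospheric pressure without touching the arenes, the aryl ethers or the carboxylic acids, and it creates no stereocentre.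

**Compound list**

1 | 4,4'-oxydibenzaldehyde | O=Cc1ccc(Oc2ccc(C=O)cc2)cc1 | starting material
2 | 4,4'-oxybis(3,5-dibromobenzaldehyde) | O=Cc1cc(Br)c(Oc2c(Br)cc(C=O)cc2Br)c(Br)c1 | intermediate
3 | 4,4'-oxybis(3,5-dibromobenzaldehyde) bis(dimethyl acetal) | COC(OC)c1cc(Br)c(Oc2c(Br)cc(C(OC)OC)cc2Br)c(Br)c1 | intermediate
4 | sodium methoxide | C[O-].[Na+] | starting material
5 | 4,4'-oxybis(3,5-dimethoxybenzaldehyde) bis(dimethyl acetal) | COC(OC)c1cc(OC)c(Oc2c(OC)cc(C(OC)OC)cc2OC)c(OC)c1 | intermediate
6 | 4,4'-oxybis(3,5-dimethoxybenzaldehyde) | COc1cc(C=O)cc(OC)c1Oc1c(OC)cc(C=O)cc1OC | intermediate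
7 | malonic acid | O=C(O)CC(=O)O | starting material
8 | 2,2'-{oxybis[(3,5-dimethoxy-4,1-phenylene)methylidene]}dimalonic acid | COc1cc(C=C(C(=O)O)C(=O)O)cc(OC)c1Oc1c(OC)cc(C=C(C(=O)O)C(=O)O)cc1OC | intermediate
9 | (2E,2'E)-3,3'-[oxybis(3,5-dimethoxy-4,1-phenylene)]diacrylic acid | COc1cc(/C=C/C(=O)O)cc(OC)c1Oc1c(OC)cc(/C=C/C(=O)O)cc1OC | intermediate
10 | apteniol E, 3,3'-[oxybis(3,5-dimethoxy-4,1-phenylene)]dipropanoic acid | COc1cc(CCC(=O)O)cc(OC)c1Oc1c(OC)cc(CCC(=O)O)cc1OC | target

**Step count**

Total steps: 6. Longest linear sequence: 6 steps (1 → 2 → 3 → 5 → 6 → 9 → 10).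

**Steps most likely to fail**

Step 3 is the greatest risk. The fourfold substitution may stall as each ring becomes more electron-rich, bromine may be lost reductively through hydride transfer from methoxide at copper, and the ether bridge may be cleaved by methoxide. The fallback sets out from 3 and replaces the direct C–OMe formation by hydroxylation followed by alkylation. Palladium-catalysed hydroxylation of the four C–Br bonds (Pd2(dba)3, 2-di-tert-butylphosphino-2',4',6'-triisopropylbiphenyl, KOH, dioxane/H2O, 100 °C, degassed) should give 4,4'-oxybis(3,5-dihydroxybenzaldehyde) bis(dimethyl acetal) F1. This is handled as its potassium phenoxide and O-methylated without delay (MeI, K2CO3, DMF, rt). The sequence comes back to the route at 5.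

Step 1 is the second risk. Bromination may stall before the fourth substitution as the rings are progressively deactivated, and the formyl groups may be oxidised under the forcing conditions needed to finish it. The fallback sets out from 1 and carries out the bromination at the carboxylic acid oxidation level, which tolerates harsher conditions. Pinnick oxidation (NaClO2, NaH2PO4, 2-methyl-2-butene, t-BuOH/H2O) should give 4,4'-oxydibenzoic acid F2. Bromination under more forcing conditions (NBS, conc. H2SO4, 80 °C), with the same matched directing effects, should give 4,4'-oxybis(3,5-dibromobenzoic acid) F3. Chemoselective reduction of the acids (BH3·THF, 0 °C → rt) should give [oxybis(3,5-dibromo-4,1-phenylene)]dimethanol F4, and benzylic oxidation (MnO2, CH2Cl2, rt) comes back to the route at 2.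

Step 5 is the third risk. Condensation or decarboxylation may remain incomplete at one of the two ends, leaving mixtures of polar acids that are hard to separate. The fallback sets out from 6 and uses a double Horner–Wadsworth–Emmons olefination (triethyl phosphonoacetate, NaH, THF, 0 °C → rt). This should give diethyl (2E,2'E)-3,3'-[oxybis(3,5-dimethoxy-4,1-phenylene)]diacrylate F5, a neutral diester that can be purified by chromatography. Saponification (LiOH, THF/H2O, rt; then aq. HCl) comes back to the route at 9.

**Further compounds**

F1 | step 3 | 4,4'-oxybis(3,5-dihydroxybenzaldehyde) bis(dimethyl acetal) | COC(OC)c1cc(O)c(Oc2c(O)cc(C(OC)OC)cc2O)c(O)c1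
F2 | step 1 | 4,4'-oxydibenzoic acid | O=C(O)c1ccc(Oc2ccc(C(=O)O)cc2)cc1
F3 | step 1 | 4,4'-oxybis(3,5-dibromobenzoic acid) | O=C(O)c1cc(Br)c(Oc2c(Br)cc(C(=O)O)cc2Br)c(Br)c1
F4 | step 1 | [oxybis(3,5-dibromo-4,1-phenylene)]dimethanol | OCc1cc(Br)c(Oc2c(Br)cc(CO)cc2Br)c(Br)c1
F5 | step 5 | diethyl (2E,2'E)-3,3'-[oxybis(3,5-dimethoxy-4,1-phenylene)]diacrylate | CCOC(=O)/C=C/c1cc(OC)c(Oc2c(OC)cc(/C=C/C(=O)OCC)cc2OC)c(OC)c1
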